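The earlier runs and the new flask come from a simulation on assumed constants; scatter was added.

With a small charge of free catalyst, the clock worth reading is live catalyst, not hours.

| flask | substrate | free catalyst | remark | time |
|---|---|---|---|---|
| Wednesday's | 0.010 M | 0.38 mM | run made earlier |  |
| flask | 0.010 M | 0.25 mM |  | 4.0 d |

Wednesday's run (percent of the substrate charged)

| time / h | target / % | isomer of the product A / % |
|---|---|---|
| 2.50 | 9.3 | 0.9 |
| 4.00 | 14.7 | 0.6 |
| 5.00 | 17.5 | 0.5 |
| 8.00 | 24.8 | 2.2 |
| 12.0 | 31.3 | 2.8 |
| 20.0 | 39.7 | 3.9 |
| 30.0 | 43.8 | 5.7 |

(scatter of a reading: 0.5 percentage points)

- the numbers in the tables scatter with a standard deviation of 0.5 percentage points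
- no earlier run changes the charge of free catalyst; that part of a forecast is a guess

1. ratio of target to isomer of the product A at 25 min
2. ratio of target to isomer of the product A at 6.0 h
3. ratio of target to isomer of the product A at 4.0 d
4. which of target and isomer of the product A there is more of at 4.0 d

On Wednesday's run, the growth of target plus isomer of the product A, taken per unit of substrate not visibly converted, falls between the first 4.00 h and the last stretch to 30.0 h. I read this as a pseudo-first-order death of free catalyst at 0.0575 /h, a reading with its scatter. Integrating gives Wednesday-hours, W: the time the flask's catalyst has worked, counted at Wednesday's full charge.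

Suppose target grows with W and the same catalyst makes isomer of the product A from target. Then the ratio falls as one over W, and the ratio times W is a constant, the isomer constant. Wednesday's last reading sets it at 110 h. For this flask it gives 405 at 25 min and 32.9 at 6.0 h.

At 4.0 d I bracket it. Death at full pace throughout gives W = 11.4 h, so a ratio of at most 9.64. Take no death at all as the other limit: W = 63.2 h, and a ratio of at least 1.74.

The forecast gave 16, 15 and 2.2 with target ahead, on “a slow, possibly uncatalysed route”, which puts its last value inside my bracket, below its upper end.

The flask gives 416, 33.6 and, inside the bracket, 5.72.

    target + free catalyst ⇌ isomer of the product A + free catalyst, rate k1*[free catalyst]*[target] forward; the back reaction follows from the equilibrium constant (K = 23.0, k = 0.0130 /M/s)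
    substrate + free catalyst → spent catalyst (k = 0.00130 /M/s)
    substrate + free catalyst ⇌ target + free catalyst, rate k3*[substrate]*[free catalyst] forward; the back reaction follows from the equilibrium constant (K = 15.0, k = 0.0330 /M/s)
    isomer of the product A + free catalyst ⇌ isomer of the product B + free catalyst, rate k4*[free catalyst]*[isomer of the product A] forward; the back reaction follows from the equilibrium constant (K = 1.20, k = 0.0520 /M/s)
    substrate → uncatalysed product (k = 1.20 × 10⁻⁶ /s)

At 4.0 d this flask still holds 12.8% of its free catalyst and 25.3% of its substrate. Now take the neighbour charged with 0.040 M of substrate. Its catalyst starts dying at 0.187 /h, and by 4.0 d its free catalyst stands at 0%. That caps W near 3.51 h, so the isomer constant gives a ratio of 31.3. That neighbour shows 29.4.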